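**Retrosynthetic overview**
- The target is cut at the exocyclic amidine C–N bond into an (R)-2-aminoimidazol-4-yl carbinol and 1-methylparabanic acid; the dione ring is bought intact and attached last, with desilylation in the same flask.
- The 2-amino group comes from the C2–H imidazole by C2 lithiation, azide transfer and hydrogenation.
- Key disconnection: the C4–CH(OH) bond is made and set (R) in one step by catalytic enantioselective transfer of an imidazol-4-yl titanium reagent (from the C4 iodide) to 4-methoxybenzaldehyde, instead of the usual ketone plus asymmetric reduction.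
- The C4 iodide comes from 4,5-diiodo-1-methylimidazole by C5-selective iodine–magnesium exchange, addition to silyl-protected 4-hydroxybenzaldehyde and ionic deoxygenation.
- Ring order: no ring is built; the purchased imidazole is decorated N1, then C5, then C4, then C2, and is finally joined to the preformed imidazolidinetrione.

Assumptions: the target stereocentre is (R) (O > imidazol-4-yl > 4-methoxyphenyl > H); the facial sense of the key step is taken from the known aryl transfers with the same catalyst, is to be confirmed on the first carbinol by Mosher ester analysis and chiral HPLC, and the (R)-ligand would be used instead if the sense proved opposite; (S)-H8-BINOL means (S)-5,5',6,6',7,7',8,8'-octahydro-1,1'-bi-2-naphthol.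

Handling: from the first carbinol onward, work-ups are kept at pH 7 or above and chromatography is on Et3N-deactivated silica, because the doubly benzylic carbinol ionises easily in protic acid.

**Step 1**
Reactants: 1 4,5-diiodo-1H-imidazole
Product: 2 4,5-diiodo-1-methyl-1H-imidazole
Conditions: MeI (1.05 equiv), K2CO3, DMF, 0 °C to rt
Reagents that add atoms: iodomethane, CI
Why: SN2 N-alkylation of the imidazolide; the two ring nitrogens of 1 are equivalent by tautomerism, so only one N-methyl isomer can form.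

**Step 2**
Reactants: 2 4,5-diiodo-1-methyl-1H-imidazole; 3 4-[(tert-butyldimethylsilyl)oxy]benzaldehyde
Product: 5 rac-{4-[(tert-butyldimethylsilyl)oxy]phenyl}(4-iodo-1-methyl-1H-imidazol-5-yl)methanol, via C5 Grignard reagent 4 (not isolated)
Conditions: EtMgBr (1.05 equiv), CH2Cl2, rt, 20 min; then 3, rt; then H2O
Reagents that add atoms: none
Why: Iodine–magnesium exchange is faster at C5, where the carbanion is stabilised by the adjacent N-methyl nitrogen, and the Grignard reagent then adds to the aldehyde (Grignard addition); the new carbinol centre is racemic and is removed in step 3.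

**Step 3**
Reactants: 5 rac-{4-[(tert-butyldimethylsilyl)oxy]phenyl}(4-iodo-1-methyl-1H-imidazol-5-yl)methanol
Product: 6 5-{4-[(tert-butyldimethylsilyl)oxy]benzyl}-4-iodo-1-methyl-1H-imidazole
Conditions: Et3SiH (3 equiv), TFA (10 equiv), CH2Cl2, 0 °C to rt; aq. NaHCO3
Reagents that add atoms: none
Why: Ionic hydrogenation, in which TFA ionises the carbinol to a cation stabilised by the para-silyloxyphenyl ring and Et3SiH delivers hydride, while the C–I bond and the aryl silyl ether are inert.

**Step 4 (key step)**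
Reactants: 6 5-{4-[(tert-butyldimethylsilyl)oxy]benzyl}-4-iodo-1-methyl-1H-imidazole; 7 4-methoxybenzaldehyde
Product: 10 (R)-(5-{4-[(tert-butyldimethylsilyl)oxy]benzyl}-1-methyl-1H-imidazol-4-yl)(4-methoxyphenyl)methanol, via C4 Grignard reagent 8 (not isolated), via imidazol-4-yltitanium triisopropoxide 9 (not isolated)
Conditions: EtMgBr (1.0 equiv), CH2Cl2, rt; ClTi(OiPr)3 (1.0 equiv), −78 °C to rt; 1,4-dioxane, filter under Ar; filtrate added over 2 h to 7 (0.8 equiv), (S)-H8-BINOL (10 mol %), Ti(OiPr)4 (1.2 equiv), toluene, 0 °C; aq. KNaC4H4O6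
Reagents that add atoms: none
Why: Proposed new method: iodine–magnesium exchange and transmetalation give an imidazol-4-yl–Ti(OiPr)3 species whose uncatalysed addition is slow compared with the ligand-accelerated pathway through the dinuclear (S)-H8-BINOLate–titanium complex, which binds aldehyde 7, blocks its Re face and delivers the heteroaryl group to the Si face to give the (R)-carbinol; the closest known reaction type is the Ti(OiPr)4/H8-BINOL-catalysed enantioselective addition of aryl-, thienyl- and furyl-titanium triisopropoxides to aromatic aldehydes, from whose uniform facial sense the (S)-ligand is chosen.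

**Step 5**
Reactants: 10 (R)-(5-{4-[(tert-butyldimethylsilyl)oxy]benzyl}-1-methyl-1H-imidazol-4-yl)(4-methoxyphenyl)methanol
Product: 12 (R)-(2-azido-5-{4-[(tert-butyldimethylsilyl)oxy]benzyl}-1-methyl-1H-imidazol-4-yl)(4-methoxyphenyl)methanol, via C2-lithio lithium alkoxide 11 (not isolated)
Conditions: n-BuLi (2.2 equiv), THF, −78 °C, 45 min; TsN3 (1.2 equiv), −78 to −20 °C; then H2O
Reagents that add atoms: 4-methylbenzenesulfonyl azide (TsN3), Cc1ccc(cc1)S(=O)(=O)N=[N+]=[N-]
Why: After the hydroxyl is converted to its lithium alkoxide (which also deactivates the carbinol C–H), the second equivalent of base lithiates the kinetically most acidic C2–H of the 1-methylimidazole, and electrophilic azide transfer from the sulfonyl azide with loss of sulfinate installs the azide without touching any bond to the stereocentre.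

**Step 6**
Reactants: 12 (R)-(2-azido-5-{4-[(tert-butyldimethylsilyl)oxy]benzyl}-1-methyl-1H-imidazol-4-yl)(4-methoxyphenyl)methanol
Product: 13 (R)-(2-amino-5-{4-[(tert-butyldimethylsilyl)oxy]benzyl}-1-methyl-1H-imidazol-4-yl)(4-methoxyphenyl)methanol
Conditions: H2 (1 atm), 5% Pd/CaCO3 (Pb(OAc)2-poisoned), EtOAc, rt, 1 h; used directly
Reagents that add atoms: none
Why: Catalytic hydrogenation of the azide to the amine over Pb-poisoned Pd/CaCO3, a catalyst too weak to hydrogenolyse the benzylic C–O bond in a neutral aprotic solvent, so the stereocentre is untouched.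

**Step 7**
Reactants: 13 (R)-(2-amino-5-{4-[(tert-butyldimethylsilyl)oxy]benzyl}-1-methyl-1H-imidazol-4-yl)(4-methoxyphenyl)methanol; 14 1-methylimidazolidine-2,4,5-trione (1-methylparabanic acid)
Product: 17 5-({4-[(R)-hydroxy(4-methoxyphenyl)methyl]-5-(4-hydroxybenzyl)-1-methyl-1H-imidazol-2-yl}amino)-3-methyl-3H-imidazole-2,4-dione (target), via O-silyl imidate 15 (not isolated), via bis-silylated amidine 16 (not isolated)
Conditions: 14 (1.5 equiv), BSA (4 equiv), MeCN, rt, 1 h; then 13, toluene, 100 °C, 12 h; then Bu4NF (4 equiv), AcOH (4 equiv), THF, 0 °C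
Reagents that add atoms: none
Why: Silyl-imidate amidination, in which BSA turns the C4 carbonyl next to N–H of 14 into an O-silyl imidate that the 2-amino group attacks by addition–elimination (this fixes the regiochemistry, C4 and not the C5 carbonyl next to N-methyl), while the carbinol is masked in the flask as its trimethylsilyl ether in a neutral aprotic medium so that it cannot ionise, and buffered fluoride then removes both silyl groups.

**Compound list**
1 | 4,5-diiodo-1H-imidazole | Ic1nc[nH]c1I | starting material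
2 | 4,5-diiodo-1-methyl-1H-imidazole | Cn1cnc(I)c1I | intermediate
3 | 4-[(tert-butyldimethylsilyl)oxy]benzaldehyde | CC(C)(C)[Si](C)(C)Oc1ccc(C=O)cc1 | starting material
4 | (4-iodo-1-methyl-1H-imidazol-5-yl)magnesium bromide | Cn1cnc(I)c1[Mg]Br | intermediate
5 | rac-{4-[(tert-butyldimethylsilyl)oxy]phenyl}(4-iodo-1-methyl-1H-imidazol-5-yl)methanol | Cn1cnc(I)c1C(O)c1ccc(O[Si](C)(C)C(C)(C)C)cc1 | intermediate
6 | 5-{4-[(tert-butyldimethylsilyl)oxy]benzyl}-4-iodo-1-methyl-1H-imidazole | Cn1cnc(I)c1Cc1ccc(O[Si](C)(C)C(C)(C)C)cc1 | intermediate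
7 | 4-methoxybenzaldehyde | COc1ccc(C=O)cc1 | starting material
8 | (5-{4-[(tert-butyldimethylsilyl)oxy]benzyl}-1-methyl-1H-imidazol-4-yl)magnesium bromide | Cn1cnc([Mg]Br)c1Cc1ccc(O[Si](C)(C)C(C)(C)C)cc1 | intermediate
9 | (5-{4-[(tert-butyldimethylsilyl)oxy]benzyl}-1-methyl-1H-imidazol-4-yl)titanium triisopropoxide | Cn1cnc([Ti](OC(C)C)(OC(C)C)OC(C)C)c1Cc1ccc(O[Si](C)(C)C(C)(C)C)cc1 | intermediate
10 | (R)-(5-{4-[(tert-butyldimethylsilyl)oxy]benzyl}-1-methyl-1H-imidazol-4-yl)(4-methoxyphenyl)methanol | COc1ccc([C@@H](O)c2ncn(C)c2Cc2ccc(O[Si](C)(C)C(C)(C)C)cc2)cc1 | intermediate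
11 | lithium (R)-(5-{4-[(tert-butyldimethylsilyl)oxy]benzyl}-2-lithio-1-methyl-1H-imidazol-4-yl)(4-methoxyphenyl)methanolate | COc1ccc([C@@H](O[Li])c2nc([Li])n(C)c2Cc2ccc(O[Si](C)(C)C(C)(C)C)cc2)cc1 | intermediate
12 | (R)-(2-azido-5-{4-[(tert-butyldimethylsilyl)oxy]benzyl}-1-methyl-1H-imidazol-4-yl)(4-methoxyphenyl)methanol | COc1ccc([C@@H](O)c2nc(N=[N+]=[N-])n(C)c2Cc2ccc(O[Si](C)(C)C(C)(C)C)cc2)cc1 | intermediate
13 | (R)-(2-amino-5-{4-[(tert-butyldimethylsilyl)oxy]benzyl}-1-methyl-1H-imidazol-4-yl)(4-methoxyphenyl)methanol | COc1ccc([C@@H](O)c2nc(N)n(C)c2Cc2ccc(O[Si](C)(C)C(C)(C)C)cc2)cc1 | intermediate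
14 | 1-methylimidazolidine-2,4,5-trione (1-methylparabanic acid) | CN1C(=O)NC(=O)C1=O | starting material
15 | 1-methyl-4-[(trimethylsilyl)oxy]-1H-imidazole-2,5-dione | CN1C(=O)N=C(O[Si](C)(C)C)C1=O | intermediate
16 | 5-{[5-{4-[(tert-butyldimethylsilyl)oxy]benzyl}-4-{(R)-(4-methoxyphenyl)[(trimethylsilyl)oxy]methyl}-1-methyl-1H-imidazol-2-yl]amino}-3-methyl-3H-imidazole-2,4-dione | COc1ccc([C@@H](O[Si](C)(C)C)c2nc(NC3=NC(=O)N(C)C3=O)n(C)c2Cc2ccc(O[Si](C)(C)C(C)(C)C)cc2)cc1 | intermediate
17 | 5-({4-[(R)-hydroxy(4-methoxyphenyl)methyl]-5-(4-hydroxybenzyl)-1-methyl-1H-imidazol-2-yl}amino)-3-methyl-3H-imidazole-2,4-dione (CNP0181743.1) | COc1ccc([C@@H](O)c2nc(NC3=NC(=O)N(C)C3=O)n(C)c2Cc2ccc(O)cc2)cc1 | target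

**Totals**
Total step count: 7. Longest linear sequence: 7 steps (1 to 17); 3, 7 and 14 are purchased and enter directly.

**Three steps most likely to fail, with fallbacks**

Step 4 (enantioselective imidazolyl transfer). The risks are coordination of N3 to titanium, racemic background addition promoted by residual magnesium salts, and an unverified facial sense. The fallback sets out from 6. Grignard reagent 8 is acylated with N-methoxy-4-methoxy-N-methylbenzamide (THF, 0 °C) to give the ketone (5-{4-[(tert-butyldimethylsilyl)oxy]benzyl}-1-methyl-1H-imidazol-4-yl)(4-methoxyphenyl)methanone F1. The stereocentre is then set by Noyori asymmetric transfer hydrogenation (RuCl[(S,S)-TsDPEN](p-cymene) or its (R,R) antipode, HCO2Na, H2O/iPrOH, 40 °C), the antipode that gives the (R)-alcohol being selected by Mosher analysis. This comes back to the route at 10.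

Step 5 (dianion lithiation and azidation). The risks are poor solubility or incomplete C2 metalation of the lithium alkoxide and competing deprotonation at the C5 benzylic CH2. The fallback sets out from 10 and reverses the polarity of the C2–N bond formation. Electrophilic bromination with NBS (1.05 equiv, THF, −20 °C), where the imidazole C2 reacts before either arene, gives (R)-(2-bromo-5-{4-[(tert-butyldimethylsilyl)oxy]benzyl}-1-methyl-1H-imidazol-4-yl)(4-methoxyphenyl)methanol F2. Pd-catalysed C–N coupling with LiN(SiMe3)2 as ammonia surrogate (Pd2(dba)3, tBuBrettPhos, THF, 60 °C, 2.5 equiv of the amide so that the hydroxyl is carried as its alkoxide) gives (R)-{2-[bis(trimethylsilyl)amino]-5-{4-[(tert-butyldimethylsilyl)oxy]benzyl}-1-methyl-1H-imidazol-4-yl}(4-methoxyphenyl)methanol F3. F3 is hydrolysed on aqueous NaHCO3 work-up and comes back to the route at 13, bypassing azide 12.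

Step 7 (amidination at 100 °C). The risks are ionisation and racemisation of the electron-rich carbinol and incomplete condensation. The fallback sets out from 13 and sets the stereocentre last. MnO2 (CH2Cl2, rt) oxidises the carbinol to the robust ketone (2-amino-5-{4-[(tert-butyldimethylsilyl)oxy]benzyl}-1-methyl-1H-imidazol-4-yl)(4-methoxyphenyl)methanone F4. F4 is condensed with 14 and BSA as in step 7, without fluoride, to 5-{[5-{4-[(tert-butyldimethylsilyl)oxy]benzyl}-4-(4-methoxybenzoyl)-1-methyl-1H-imidazol-2-yl]amino}-3-methyl-3H-imidazole-2,4-dione F5. Asymmetric transfer hydrogenation (RuCl[(S,S)-TsDPEN](p-cymene) or its antipode, HCO2Na, H2O/THF, 40 °C) gives 5-{[5-{4-[(tert-butyldimethylsilyl)oxy]benzyl}-4-[(R)-hydroxy(4-methoxyphenyl)methyl]-1-methyl-1H-imidazol-2-yl]amino}-3-methyl-3H-imidazole-2,4-dione F6. Bu4NF/AcOH (THF, 0 °C) then comes back to the route at 17.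

**Further compounds**
F1 | step 4 | (5-{4-[(tert-butyldimethylsilyl)oxy]benzyl}-1-methyl-1H-imidazol-4-yl)(4-methoxyphenyl)methanone | COc1ccc(C(=O)c2ncn(C)c2Cc2ccc(O[Si](C)(C)C(C)(C)C)cc2)cc1
F2 | step 5 | (R)-(2-bromo-5-{4-[(tert-butyldimethylsilyl)oxy]benzyl}-1-methyl-1H-imidazol-4-yl)(4-methoxyphenyl)methanol | COc1ccc([C@@H](O)c2nc(Br)n(C)c2Cc2ccc(O[Si](C)(C)C(C)(C)C)cc2)cc1
F3 | step 5 | (R)-{2-[bis(trimethylsilyl)amino]-5-{4-[(tert-butyldimethylsilyl)oxy]benzyl}-1-methyl-1H-imidazol-4-yl}(4-methoxyphenyl)methanol | COc1ccc([C@@H](O)c2nc(N([Si](C)(C)C)[Si](C)(C)C)n(C)c2Cc2ccc(O[Si](C)(C)C(C)(C)C)cc2)cc1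
F4 | step 7 | (2-amino-5-{4-[(tert-butyldimethylsilyl)oxy]benzyl}-1-methyl-1H-imidazol-4-yl)(4-methoxyphenyl)methanone | COc1ccc(C(=O)c2nc(N)n(C)c2Cc2ccc(O[Si](C)(C)C(C)(C)C)cc2)cc1
F5 | step 7 | 5-{[5-{4-[(tert-butyldimethylsilyl)oxy]benzyl}-4-(4-methoxybenzoyl)-1-methyl-1H-imidazol-2-yl]amino}-3-methyl-3H-imidazole-2,4-dione | COc1ccc(C(=O)c2nc(NC3=NC(=O)N(C)C3=O)n(C)c2Cc2ccc(O[Si](C)(C)C(C)(C)C)cc2)cc1
F6 | step 7 | 5-{[5-{4-[(tert-butyldimethylsilyl)oxy]benzyl}-4-[(R)-hydroxy(4-methoxyphenyl)methyl]-1-methyl-1H-imidazol-2-yl]amino}-3-methyl-3H-imidazole-2,4-dione | COc1ccc([C@@H](O)c2nc(NC3=NC(=O)N(C)C3=O)n(C)c2Cc2ccc(O[Si](C)(C)C(C)(C)C)cc2)cc1
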